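## Retrosynthetic overview

- **Feature:** pyran ring C (O1–C2–C3–C4–C4a–C8a) carries ring B at C2 and ring D at C4 on the same face, and O1 is a phenolic oxygen of ring A. This is the retron of a hetero-Diels–Alder reaction between the ring A o-quinone methide O1=C8a–C4a=C4 and the styrene C3=C2 of ring B.
- **Disconnections:** (a) four O-benzyl groups, removed last; (b) C3–C4 and O1–C2 of ring C in one catalytic asymmetric [4+2] step that sets C2 and C4; (c) C4–C4a of the benzhydrol, from a ring A arylmagnesium and a ring D aldehyde; (d) the formyl and 9-phenylnonanoyl groups on phloroglucinol.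
- **Ring order:** rings A, B, D and the terminal phenyl are bought as arenes. Ring C is the only ring formed, in the penultimate step.

Key step: step 9

**Remark on the catalyst:** the phosphoric acid enantiomer that furnishes the (2R,4R) series is the one used. The sense of induction must be confirmed on the first run, and both enantiomers of the acid are equally available.

**Remark on stereochemistry:** flavan numbering is used throughout. CIP analysis of the target SMILES gives (2R,4R), which is the 2,4-cis isomer.

**Remark on design:**
- The ortho phenol of ring A travels as an allyl ether, because an o-silyloxyaryl metal would undergo 1,3 O→C silyl shift and acid-labile groups cannot be removed next to the benzhydrol.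
- The aryl metal is made by Br/Li exchange, not from magnesium metal.
- The ketone is tolerated in the addition because of its steric shielding.

## Route

Step 1
Reactants: 1 phloroglucinol; 2 9-phenylnonanoic acid
Product: 3 9-phenyl-1-(2,4,6-trihydroxyphenyl)nonan-1-one
Conditions: BF3·OEt2 (as solvent), 85 °C
Reagents that add atoms: none
Why: Friedel–Crafts (Nencki-type) C-acylation, in which the BF3-activated acid is taken up by the threefold activated ring of 1, far more nucleophilic than the terminal phenyl of 2, and the chelated aryl ketone formed is deactivated towards a second acylation.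

Step 2
Reactants: 3 9-phenyl-1-(2,4,6-trihydroxyphenyl)nonan-1-one
Product: 4 9-phenyl-1-[2,4,6-tris(benzyloxy)phenyl]nonan-1-one
Conditions: BnBr (4 equiv), K2CO3, DMF, 70 °C
Reagents that add atoms: benzyl bromide, BrCc1ccccc1
Why: Threefold Williamson etherification, in which heating in a dipolar aprotic solvent also alkylates the two carbonyl-chelated ortho phenols and the acyl group lowers ring nucleophilicity enough to keep C-benzylation minor.

Step 3
Reactants: 4 9-phenyl-1-[2,4,6-tris(benzyloxy)phenyl]nonan-1-one
Product: 6 2,4,6-tris(benzyloxy)-3-(9-phenylnonanoyl)benzaldehyde, via aryl iminium chloride 5 (not isolated)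
Conditions: POCl3 (1.5 equiv), DMF, 0 °C → rt; then H2O
Reagents that add atoms: N,N-dimethylformamide, CN(C)C=O; water, O
Why: Vilsmeier–Haack formylation, in which the free ring position is ortho, ortho and para to three benzyloxy groups and meta to a carbonyl twisted out of conjugation, so ring attack at or below room temperature should outrun chloroformylation of the hindered ketone, and the first formyl group shuts down a second attack.

Step 4
Reactants: 7 4-bromoresorcinol
Product: 8 5-(benzyloxy)-2-bromophenol
Conditions: BnBr (1.0 equiv), K2CO3 (1.0 equiv), acetone, reflux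
Reagents that add atoms: benzyl bromide, BrCc1ccccc1
Why: Selective Williamson mono-etherification, in which the unhindered and more nucleophilic phenoxide para to bromine reacts ahead of the bromine-flanked ortho phenoxide, and regioisomer and diether are removed by chromatography.

Step 5
Reactants: 8 5-(benzyloxy)-2-bromophenol
Product: 9 2-(allyloxy)-4-(benzyloxy)-1-bromobenzene
Conditions: allyl bromide, K2CO3, DMF, rt
Reagents that add atoms: allyl bromide, C=CCBr
Why: Williamson etherification of the remaining phenol, giving an allyl ether that tolerates organolithium and organomagnesium reagents at low temperature and can later be removed under neutral conditions.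

Step 6
Reactants: 9 2-(allyloxy)-4-(benzyloxy)-1-bromobenzene; 6 2,4,6-tris(benzyloxy)-3-(9-phenylnonanoyl)benzaldehyde
Product: 12 1-{3-[(2-(allyloxy)-4-(benzyloxy)phenyl)(hydroxy)methyl]-2,4,6-tris(benzyloxy)phenyl}-9-phenylnonan-1-one (racemic), via aryllithium 10 (not isolated), via arylmagnesium bromide 11 (not isolated)
Conditions: 9, n-BuLi, THF, −78 °C; MgBr2·OEt2, −78 → −30 °C; 6, THF, −78 → 0 °C; H2O
Reagents that add atoms: none
Why: Bromine–lithium exchange (chosen over magnesium metal, whose radical pathway would let the o-allyloxyaryl radical cyclise), transmetalation and Grignard 1,2-addition, in which the formyl group is the only accessible electrophile because the ketone, flanked by two benzyloxy groups and twisted out of the ring plane, resists addition and any magnesium enolate returns the ketone on quench; the new carbinol centre is racemic, which is irrelevant because it becomes sp2 in step 9.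

Step 7
Reactants: 12 allyl-protected benzhydrol
Product: 13 1-{2,4,6-tris(benzyloxy)-3-[(4-(benzyloxy)-2-hydroxyphenyl)(hydroxy)methyl]phenyl}-9-phenylnonan-1-one (racemic)
Conditions: Pd(PPh3)4 (5 mol %), morpholine, THF, rt; pH 7 work-up, Et3N-deactivated silica
Reagents that add atoms: none
Why: Tsuji–Trost-type deallylation, in which zerovalent palladium ionises only the aryl allyl ether and morpholine takes up the allyl group, so the phenol is released under neutral to weakly basic conditions that leave the benzyl ethers, the ketone and the acid-labile benzhydrol untouched.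

Step 8
Reactants: 14 4-acetoxystyrene
Product: 15 4-vinylphenol
Conditions: K2CO3 (cat.), MeOH, 0 °C → rt; used at once
Reagents that add atoms: none
Why: Base-catalysed transesterification of the aryl acetate, with cold, mild conditions and immediate use to avoid polymerisation of the vinylphenol.

Step 9
Reactants: 13 o-hydroxybenzhydrol; 15 4-vinylphenol
Product: 17 1-{2,4,6-tris(benzyloxy)-3-[(2R,4R)-7-(benzyloxy)-2-(4-hydroxyphenyl)chroman-4-yl]phenyl}-9-phenylnonan-1-one, via o-quinone methide 16 (not isolated)
Conditions: 3,3'-bis(2,4,6-triisopropylphenyl)-1,1'-binaphthyl-2,2'-diyl hydrogen phosphate (10 mol %, enantiomer chosen for the (2R,4R) cycloadduct), 4 Å MS, toluene–CH2Cl2, −20 → 0 °C, 15 (2 equiv) added slowly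
Reagents that add atoms: none
Why: The phosphoric acid protonates the carbinol OH of 13 and water leaves, giving the (E)-o-quinone methide 16 (heterodiene O1=C8a–C4a=C4) that stays hydrogen-bonded to the catalyst through O1, and the CH2 terminus of 15 (future C3) attacks the electrophilic C4 while O1 closes onto the developing benzylic cation at C2, an asynchronous inverse-electron-demand oxa-Diels–Alder reaction. The closest known reaction type is the chiral-phosphoric-acid-catalysed [4+2] cycloaddition of o-quinone methides released in situ from o-hydroxybenzhydrols with hydroxystyrenes, vinylindoles and enamides, which gives 2,4-cis-chromans. Ring C closes as a [4+2] cycloaddition, and in the stepwise limit this is conjugate addition at C4 followed by 6-exo-trig capture of the p-quinone-methide-like cation at C2 by O1. C4 is controlled by the catalyst, whose P–OH donates to O1 of 16 while its P=O accepts the 4'-OH of 15, so that the triisopropylphenyl walls leave one face of C4 open. C2 is controlled relative to C4 by the endo placement of ring B under the heterodiene together with the E geometry of 16, which puts both aryl groups on the same face (2,4-cis). The step needs quinone methide formation on ring A only (ring D has no free phenol, and O7 is benzylated so no p-quinone methide can arise), head-to-tail regiochemistry (polarity match of C4 with the styrene terminus), and suppression of acid-induced oligomerisation of 15 (weak acid, low temperature, slow addition).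

Step 10
Reactants: 17 tetra-O-benzyl cycloadduct
Product: 18 1-{2,4,6-trihydroxy-3-[(2R,4R)-7-hydroxy-2-(4-hydroxyphenyl)chroman-4-yl]phenyl}-9-phenylnonan-1-one (target)
Conditions: H2 (1 atm), 10% Pd/C, EtOAc–MeOH, rt
Reagents that add atoms: none
Why: Heterogeneous catalytic hydrogenolysis, in which the four aryl benzyl ethers are cleaved quickly at atmospheric pressure whereas the cyclic C2–O1 benzylic ether, the doubly ortho-substituted and then chelated ketone and the arenes react much more slowly, and the neutral medium leaves C2 and C4 untouched.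

## Compound list

1 | phloroglucinol | Oc1cc(O)cc(O)c1 | starting material
2 | 9-phenylnonanoic acid | O=C(O)CCCCCCCCc1ccccc1 | starting material
3 | 9-phenyl-1-(2,4,6-trihydroxyphenyl)nonan-1-one | O=C(CCCCCCCCc1ccccc1)c1c(O)cc(O)cc1O | intermediate
4 | 9-phenyl-1-[2,4,6-tris(benzyloxy)phenyl]nonan-1-one | O=C(CCCCCCCCc1ccccc1)c1c(OCc2ccccc2)cc(OCc2ccccc2)cc1OCc1ccccc1 | intermediate
5 | N,N-dimethyl aryl iminium chloride of 6 (not isolated) | C[N+](C)=Cc1c(OCc2ccccc2)cc(OCc2ccccc2)c(C(=O)CCCCCCCCc2ccccc2)c1OCc1ccccc1.[Cl-] | intermediate
6 | 2,4,6-tris(benzyloxy)-3-(9-phenylnonanoyl)benzaldehyde | O=Cc1c(OCc2ccccc2)cc(OCc2ccccc2)c(C(=O)CCCCCCCCc2ccccc2)c1OCc1ccccc1 | intermediate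
7 | 4-bromoresorcinol | Oc1ccc(Br)c(O)c1 | starting material
8 | 5-(benzyloxy)-2-bromophenol | Oc1cc(OCc2ccccc2)ccc1Br | intermediate
9 | 2-(allyloxy)-4-(benzyloxy)-1-bromobenzene | C=CCOc1cc(OCc2ccccc2)ccc1Br | intermediate
10 | [2-(allyloxy)-4-(benzyloxy)phenyl]lithium (not isolated) | [Li]c1ccc(OCc2ccccc2)cc1OCC=C | intermediate
11 | [2-(allyloxy)-4-(benzyloxy)phenyl]magnesium bromide (not isolated) | Br[Mg]c1ccc(OCc2ccccc2)cc1OCC=C | intermediate
12 | allyl-protected benzhydrol, racemic | O=C(CCCCCCCCc1ccccc1)c1c(OCc2ccccc2)cc(OCc2ccccc2)c(C(O)c2ccc(OCc3ccccc3)cc2OCC=C)c1OCc1ccccc1 | intermediate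
13 | (4-benzyloxy-2-hydroxyphenyl)[3-(9-phenylnonanoyl)-2,4,6-tris(benzyloxy)phenyl]methanol, racemic | O=C(CCCCCCCCc1ccccc1)c1c(OCc2ccccc2)cc(OCc2ccccc2)c(C(O)c2ccc(OCc3ccccc3)cc2O)c1OCc1ccccc1 | intermediate
14 | 4-acetoxystyrene | CC(=O)Oc1ccc(C=C)cc1 | starting material
15 | 4-vinylphenol | C=Cc1ccc(O)cc1 | intermediate
16 | (E)-o-quinone methide of ring A, ring D on the exocyclic carbon (not isolated) | O=C1C=C(OCc2ccccc2)C=C/C1=C\c1c(OCc2ccccc2)cc(OCc2ccccc2)c(C(=O)CCCCCCCCc2ccccc2)c1OCc1ccccc1 | intermediate
17 | (2R,4R)-tetra-O-benzyl cycloadduct, 4'-OH free, 2,4-cis | O=C(CCCCCCCCc1ccccc1)c1c(OCc2ccccc2)cc(OCc2ccccc2)c([C@@H]2C[C@H](c3ccc(O)cc3)Oc3cc(OCc4ccccc4)ccc32)c1OCc1ccccc1 | intermediate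
18 | 1-{2,4,6-trihydroxy-3-[(2R,4R)-7-hydroxy-2-(4-hydroxyphenyl)chroman-4-yl]phenyl}-9-phenylnonan-1-one | O=C(CCCCCCCCc1ccccc1)c1c(O)cc(O)c([C@@H]2C[C@H](c3ccc(O)cc3)Oc3cc(O)ccc32)c1O | target

## Step count

Total step count: 10. Longest linear sequence: 7 (steps 1, 2, 3, 6, 7, 9, 10).

## Steps most likely to fail

**Step 9.**
- *Risk:* The two ortho benzyloxy groups of the twisted ring D shield both faces of C4, and the para hydroxyl of 15 sits far from the reacting alkene. The addition may therefore be slow, 15 may oligomerise under acid, facial discrimination may be poor, and reversible opening of the C2–O1 bond may erode the cis relationship.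
- *Fallback:* asymmetric induction is replaced by resolution, setting out from 13 and 15 and coming back at 17.
  - The cycloaddition is run with achiral diphenyl hydrogen phosphate, (PhO)2P(O)OH, or a stronger achiral Brønsted acid if needed. This gives 17 together with its mirror image, the (2S,4S)-cycloadduct F1.
  - The free 4'-OH of the racemate is esterified with (1S,4R)-camphanic chloride (Et3N, DMAP, CH2Cl2). This gives the camphanate of 17 F2 and the camphanate of the mirror image F3.
  - The two diastereomers are separated by crystallisation or chromatography.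
  - Brief methanolysis of F2 (K2CO3, MeOH, 0 °C) returns 17.

**Step 6.**
- *Risk:* Enolisation of, or addition to, the ketone may compete with attack on the hindered, electron-rich aldehyde. This would use up the aryl metal and leave the conversion incomplete.
- *Fallback:* the order of events is inverted so that no ketone is present when the aryl metal is used. It sets out from 9 (through 11) and 2 and comes back at 12.
  - Purchased 1,3,5-tris(benzyloxy)benzene is formylated (POCl3, DMF) to 2,4,6-tris(benzyloxy)benzaldehyde F4.
  - Bromination (NBS, MeCN) gives 3-bromo-2,4,6-tris(benzyloxy)benzaldehyde F5.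
  - Addition of 11 gives the bromo benzhydrol F6.
  - Acid 2 is converted (carbonyldiimidazole, MeNHOMe·HCl) into N-methoxy-N-methyl-9-phenylnonanamide F7.
  - F6 is treated with n-BuLi (2.1 equiv, THF, −78 °C; O-deprotonation, then Br/Li exchange) and then with F7. This Weinreb-type ketone synthesis gives 12.

**Step 3.**
- *Risk:* If ring attack needs heating, chloroformylation at the enolisable ketone may compete with it.
- *Fallback:* formylation is moved ahead of protection, setting out from 3 and coming back at 6.
  - Rieche formylation of the free acylphloroglucinol 3 (Cl2CHOMe 1.1 equiv, TiCl4, CH2Cl2, −20 → 0 °C, aqueous work-up) gives 2,4,6-trihydroxy-3-(9-phenylnonanoyl)benzaldehyde F8. At this stage there are no benzyl ethers to lose and the chelated ketone is inert.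
  - Threefold Williamson benzylation (BnBr, K2CO3, DMF, 70 °C) gives 6.

## Further compounds

F1 | step 9 | (2S,4S)-tetra-O-benzyl cycloadduct, mirror image of 17 | O=C(CCCCCCCCc1ccccc1)c1c(OCc2ccccc2)cc(OCc2ccccc2)c([C@H]2C[C@@H](c3ccc(O)cc3)Oc3cc(OCc4ccccc4)ccc32)c1OCc1ccccc1
F2 | step 9 | 4'-O-[(1S,4R)-camphanoyl] ester of 17 | O=C(CCCCCCCCc1ccccc1)c1c(OCc2ccccc2)cc(OCc2ccccc2)c([C@@H]2C[C@H](c3ccc(OC(=O)[C@@]45CC[C@@](C)(C(=O)O4)C5(C)C)cc3)Oc3cc(OCc4ccccc4)ccc32)c1OCc1ccccc1
F3 | step 9 | 4'-O-[(1S,4R)-camphanoyl] ester of F1 | O=C(CCCCCCCCc1ccccc1)c1c(OCc2ccccc2)cc(OCc2ccccc2)c([C@H]2C[C@@H](c3ccc(OC(=O)[C@@]45CC[C@@](C)(C(=O)O4)C5(C)C)cc3)Oc3cc(OCc4ccccc4)ccc32)c1OCc1ccccc1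
F4 | step 6 | 2,4,6-tris(benzyloxy)benzaldehyde | O=Cc1c(OCc2ccccc2)cc(OCc2ccccc2)cc1OCc1ccccc1
F5 | step 6 | 3-bromo-2,4,6-tris(benzyloxy)benzaldehyde | O=Cc1c(OCc2ccccc2)cc(OCc2ccccc2)c(Br)c1OCc1ccccc1
F6 | step 6 | [2-(allyloxy)-4-(benzyloxy)phenyl][3-bromo-2,4,6-tris(benzyloxy)phenyl]methanol, racemic | OC(c1ccc(OCc2ccccc2)cc1OCC=C)c1c(OCc2ccccc2)cc(OCc2ccccc2)c(Br)c1OCc1ccccc1
F7 | step 6 | N-methoxy-N-methyl-9-phenylnonanamide | CON(C)C(=O)CCCCCCCCc1ccccc1
F8 | step 3 | 2,4,6-trihydroxy-3-(9-phenylnonanoyl)benzaldehyde | O=Cc1c(O)cc(O)c(C(=O)CCCCCCCCc2ccccc2)c1O
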